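4 questions stand below: 3 of them ask for the same share in 3 flasks, and the last ranks those shares.

| setting | larch | ash | oak |
|---|---|---|---|
| starting material | 0.20 M | 0.20 M | 0.20 M |
| coupling partner | 0.800 M | 0.800 M | 0.800 M |
| protic impurity | 0.100 M | 0.100 M | 0.100 M |
| catalyst | 0.40 mM | 0.40 mM | 0.40 mM |
| time | 1.0 h | 1.0 h | 1.0 h |
| remark | at 100 °C until 40 min, from then on at 120 °C |  |  |
| temperature |  | 120 °C | 100 °C |

    starting material + coupling partner ⇌ target (K1 = 0.70 M⁻¹, k1 = 0.049 M⁻¹ min⁻¹, Ea1 = 62.0 kJ mol⁻¹, ΔH1 = −30.0 kJ mol⁻¹)
    starting material + coupling partner ⇌ isomer of the product (K2 = 3.1 M⁻¹, k2 = 0.0012 M⁻¹ min⁻¹, Ea2 = 110 kJ mol⁻¹, ΔH2 = −23.0 kJ mol⁻¹)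
    target + catalyst ⇌ isomer of the product + catalyst, rate k3*[catalyst]*[target] forward; the back reaction follows from the equilibrium constant (k3 = 34 M⁻¹ min⁻¹, Ea3 = 62.0 kJ mol⁻¹)
    starting material → decomposition product (k4 = 1.4 × 10⁻⁵ min⁻¹, Ea4 = 123 kJ mol⁻¹)
    starting material + protic impurity → quenched substrate (k5 = 0.016 M⁻¹ min⁻¹, Ea5 = 82.0 kJ mol⁻¹)
    (constants at 100 °C)

- which flask leads in share of target in all that became target or isomer of the product ("all alike" within 1.5 percentage points) (larch / ash / oak / all alike)
- share of target in all that became target or isomer of the product, larch
- share of target in all that became target or isomer of the product, ash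
- share of target in all that became target or isomer of the product, oak

- the constants hold at 100 °C; other temperatures follow from the activation energies and enthalpies

Two colleagues dispute this share. The first holds that the flasks stand under thermodynamic control. The catalyst is a trace against 0.20 M of starting material, but it appears on both sides of its step and is never consumed, so she expects target and isomer of the product to reach the ratio set by the equilibrium constant of the catalysed step, 4.43 at 100 °C. That gives a share of 18.4%. The enthalpy of that step is 7.00 kJ mol⁻¹, so her share sinks somewhat at 120 °C, and she expects larch, ash and oak to stand close to this figure.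

The second answers that an equilibrium is reached at a rate, and that the rate must be counted. At 100 °C the rate constant for target is 40.8 times that for the isomer, so target is made far faster, and the share begins near 100%. He takes her figure as the end point at 100 °C, and the gap above it as shrinking by a constant fraction per unit time, as [catalyst] stays at its charge.

I side with him and reckon in powers of 10. Take the constant of the catalysed step and multiply it by [catalyst]. Multiply that by one plus the inverse of the equilibrium constant, which counts the back reaction, then by the time, and divide by ln 10. For oak this gives 0.434. This number, the decades of relaxation, is the power of 10 by which the gap has shrunk.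

So oak's share is that end point plus the remaining gap, 48.4%. Heat speeds the catalysed step by 2.8, which gives ash 1.20 decades and, with the end point at 100 °C kept as a rough value, 23.5%. Decades add up, so larch counts 40 min cold and 20.0 min hot, which gives 0.690 decades and, with the same rough end point, 35.1%. I therefore put oak in front.

The forecast also has oak in front, with 35% for larch, 23% for ash and 53% for oak, the last higher than my oak figure: “so the cool oak flask keeps the most target”.

The simulation gives 34.1% in larch, 23.7% in ash and 53.5% in oak, so oak leads.

Oak, with 0.434 decades, stands 5.1 percentage points above my figure. Her view belongs to long times: at 10.0 h oak stands at 17.6%, larch at 16.3% and ash at 16.3%. In larch at 1.00 h, step one relaxes with a half-life of 1.63 min, shorter than the 0.256 h of the catalysed exchange. The slower of the two is the clock the decades count. A neighbour of larch with 0.0010 M of catalyst should reach 1.72 decades and, with the same rough end point, 20.0%. Computed, that neighbour gives 22.3%.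

All constants were set for the occasion, and the outcome is calculated.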